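Late in Thursday's run, at 10.0 h, X still led at 59.2% of the J charged, but G stood at 29.0% and was climbing, so I asked when G would take over in the new flasks.

| flask | J | remark | time |
|---|---|---|---|
| Thursday's | 0.025 M | run made earlier |  |
| Monday's | 0.10 M | run made earlier |  |
| noon | 0.050 M |  | 10 h |
| winter | 0.050 M |  | 15 h |
| dawn | 0.050 M |  | 8.0 h |

| run | time / h | X / % | Q / % | G / % | J / % |
|---|---|---|---|---|---|
| Thursday's | 2.50 | 87.9 | 1.6 | 8.5 | 0.8 |
| Thursday's | 5.00 | 76.3 | 3.8 | 15.8 | 0 |
| Thursday's | 8.00 | 63.6 | 8.5 | 25.5 | 0 |
| Thursday's | 10.0 | 59.2 | 10.9 | 29.0 | 0 |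
| Monday's | 2.50 | 85.9 | 0.6 | 9.3 | 0.1 |
| Monday's | 5.00 | 76.4 | 4.8 | 17.8 | 0 |
| Monday's | 8.00 | 64.7 | 6.4 | 25.8 | 0 |
| Monday's | 10.0 | 57.8 | 10.7 | 29.1 | 0 |

(each reading ± 1 percentage point)

- which of these there is most of at the end, counted by the J in it, noon (G / J / X / Q)
- which of these there is most of at the end, counted by the J in it, winter (G / J / X / Q)
- which of these there is most of at the end, counted by the J in it, dawn (G / J / X / Q)
- how much there is at the end of the one of these that leads, in percent of the J charged: noon
- how much there is at the end of the one of these that leads, in percent of the J charged: winter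
- how much there is at the end of the one of these that leads, in percent of the J charged: dawn

- a reading of J is of its free form alone

I read the runs as a ladder. The first rung was J: in Thursday's run it was down to 0.8% at 2.50 h and read 0% at 5.00 h. A reading of J is of its free form, so I took this as free J within the scatter of 1 percentage point of nothing, and reckoned on from there with X, G and Q. The second rung was the first-order decay of X, taken between the first and last readings:

k(X) = ln(c(X) first / c(X) last) / elapsed time = 0.0527 h⁻¹ in Thursday's run, 0.0528 h⁻¹ in Monday's

half-life of X = ln(2) / k(X) = 13.2 h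

This rate held from c(J) 0.025 M to 0.10 M, so I carried it to the flasks at 0.050 M. The last rung was the split of what had left X, read at the last Thursday reading:

f = c(G) / (c(G) + c(Q)) = 72.7%

With the charge taken as sitting in X, G and Q, the two curves meet here:

c(X) at the crossing = f / (1 + f) = 42.1%

t(crossing) = 10.0 h + ln(59.2% / 42.1%) / k(X) = 16.5 h

I called this the handover time, the time at which G overtakes X. The share f had been 80.6% at 5.00 h and was falling, so the true crossing could lie somewhat later. Dawn at 8.0 h and noon at 10 h stood before the half-life. Winter at 15 h stood past it but 1.50 h before the handover, so I expected X to lead in each.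

The forecast named X, X and X for noon, winter and dawn, at 58.5%, 45.5% and 64.5%, holding that “the 0.050 M runs should follow the same curves”.

The lead stayed with X at noon at 58.6%, with X in winter at 44.7%, and with X at dawn at 65.3%.

    J → X (k = 5.09 × 10⁻⁴ s⁻¹)
    X → G (k = 1.53 × 10⁻⁵ s⁻¹)
    G ⇌ Q (K = 0.710, k = 3.28 × 10⁻⁵ s⁻¹)
    J ⇌ L (K = 0.990, k = 1.14 × 10⁻⁵ s⁻¹)

The winter flask came closest: at 15.0 h G stood at 35.9%, behind X by 8.9 points, with the handover time 16.5 h still ahead. Read at 20 h, past the handover time, the dawn recipe had G in front, at 41.3% against X at 34.2%.

The data are simulated for substances that don't exist, and the scatter is random.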